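Readings and results were generated by integration with constants of no real substance; noise was put on by code.

Free catalyst, which is single-handed, was charged at two levels in the earlier runs, and from these I had to judge two later flasks.

all flasks: left-handed substrate 20 mM; right-handed substrate 20 mM

| run | reagent | free catalyst | remark | time |
|---|---|---|---|---|
| beta | 40 mM | 14 µM | run made earlier |  |
| alpha | 40 mM | 56 µM | run made earlier |  |
| blue | 40.0 mM | 28 µM |  | 20 h |
| green | 40.0 mM | 28 µM |  | 80 h |

| run | time / h | left-handed product / % | right-handed product / % |
|---|---|---|---|
| beta | 1.50 | 8.6 | 9.2 |
| beta | 2.50 | 13.5 | 13.4 |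
| beta | 4.00 | 19.7 | 17.3 |
| beta | 8.00 | 27.2 | 22.6 |
| beta | 12.0 | 32.8 | 23.8 |
| beta | 20.0 | 36.0 | 27.0 |
| alpha | 1.50 | 28.8 | 25.8 |
| alpha | 2.50 | 35.8 | 31.3 |
| alpha | 4.00 | 42.1 | 34.3 |
| alpha | 8.00 | 45.3 | 37.3 |
| alpha | 12.0 | 46.6 | 37.8 |
| alpha | 20.0 | 46.3 | 38.9 |

(scatter of a reading: 0.5 percentage points)

* the winner by excess of left-handed product over right-handed product in the product; "neither" if no more than 2 percentage points parts them (blue / green / neither)
* excess of left-handed product over right-handed product in the product at the end, blue
* excess of left-handed product over right-handed product in the product at the end, green

- free catalyst is single-handed; left-handed substrate and right-handed substrate are mirror images of each other, charged as a racemate, each of them at the stated concentration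
- the earlier runs were read with a standard deviation of 0.5 percentage points
- steps that have been proposed: free catalyst + left-handed substrate <-> catalyst intermediate A; free catalyst + right-handed substrate <-> catalyst intermediate B; reagent + catalyst intermediate A -> free catalyst + left-handed product; reagent + catalyst intermediate B -> free catalyst + right-handed product; 2 free catalyst -> spent catalyst; 2 reagent -> homo dimer; reagent <-> dormant form
- an excess is below zero if the other one leads

1. With concentrations held and no catalyst lost, each proposed product step runs through a catalyst intermediate, so its rate scales with the [free catalyst] charged.

2. Blue's end therefore came at 10.0 h of scaled time, the hours of a run times its [free catalyst] charge over alpha's. Green's end came at 40.0 h.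

3. The scaling was not exact. Beta's last reading, at 5.00 h scaled, showed 63.0% total product, less than alpha's 76.4% at 4.00 h. That pointed to a loss that follows the clock, not the catalyst.

4. Alpha's excess read 9.69% at 8.00 h and 8.69% at 20.0 h. This was a drift of 1 percentage point, less than the margin of 2 points.

5. Blue's scaled end lay later than that 8.00 h, and green's later still. I therefore expected neither to win, with both excesses between alpha's last reading and beta's 14.3%.

The forecast gave neither, with 12% for blue and 11.5% for green: “Later conversion adds little and slightly erodes the excess”.

The flasks gave 13.0% for blue and 13.1% for green, so the answer was neither.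

    free catalyst + left-handed substrate ⇌ catalyst intermediate A (K = 340 /M, k = 1100 /M/min)
    free catalyst + right-handed substrate ⇌ catalyst intermediate B (K = 240 /M, k = 3100 /M/min)
    reagent + catalyst intermediate A → free catalyst + left-handed product (k = 460 /M/min)
    reagent + catalyst intermediate B → free catalyst + right-handed product (k = 180 /M/min)
    2 free catalyst → spent catalyst (k = 23.0 /M/min)
    2 reagent → homo dimer (k = 0.0540 /M/min)
    reagent ⇌ dormant form (K = 0.270, k = 0.00180 /min)

At blue's scaled 10.0 h, unbound reagent, the limiting reagent, stood at 0.42% of its charge. A neighbour of blue charged with 0.070 mM of free catalyst reached 25.0 h scaled, with unbound reagent at 0.074% and an excess of 8.74%, less than green's 13.1% at scaled 40.0 h, so these flasks' excesses did not follow scaled time. The main reason blue's excess favours left-handed product is the return of catalyst intermediate B to free catalyst and right-handed substrate. In the blue run without that return, the excess was −31.3%.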